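## The problem

Ruixianglangdusu B (17) is a 3,3'-biflavanone. Two 2-(4-methoxyphenyl)chroman-4-one units are joined through C3–C3', so the four stereocentres C2, C3, C3' and C2' form one contiguous chain, (2S,3R,3'R,2'S), with a 2,3-trans relationship in each pyranone ring. The halves differ in one detail only, a free hydroxyl at C7 against a methyl ether at C7'. The two phloroglucinol-derived rings therefore have to enter as different building blocks, since a symmetrical dimer could not be differentiated cleanly afterwards. C3 and C3' lie α to the ketones, are epimerisable, and prefer the trans arrangement, so each can be controlled by its neighbour C2 or C2'. C2 and C2' are benzylic, four bonds apart, and cannot be corrected without ring opening, so their absolute and mutual configuration must come from a reagent or catalyst. The fragile parts are the pyranone rings (base opens them by retro-oxa-Michael reaction, which racemises C2 and scrambles C3), the 4-methoxybenzylic C2–O bonds (hydrogenolysis, strong acid) and the phloroglucinol-type phenols, which must stay masked to the end and be released without base. The enabling feature is that in each pyranone ring the ether bond O1–C2 (O1'–C2') lies β to the C4 (C4') ketone. Opening both rings at these bonds leaves C3–C3' as the central bond of a flat, achiral 2,3-diaroyl-1,4-bis(4-methoxyphenyl)buta-1,3-diene, whose carbon skeleton is that of a bis(arylidene)succinic acid.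

## Retrosynthesis

**17 ⇒ 16.** No skeletal bond is cut. The phenols at C5, C7 and C5' are masked as methoxymethyl ethers. Acetals are preferred to benzyl ethers (hydrogenolysis next to two benzylic C–O bonds) and to methyl ethers (no reagent would spare the 7'- and 4-methoxy groups). They leave in dilute acid, the medium in which a flavanone neither ring-opens nor epimerises.

**16 ⇒ 15.** The bonds O1–C2 and O1'–C2' are cut. Cutting C2–aryl or C4–C4a instead would leave the rings or the stereocentres to be made elsewhere. This cut removes both pyranone rings and all four stereocentres at once, and bichalcone 15 is achiral. The forward reaction must close two rings 6-endo with control of the face of each β-carbon by a chiral amine–thiourea catalyst, and must protonate C3 and C3' to the trans arrangement.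

**15 ⇒ 14.** The two nucleophilic phenols are unveiled from the fully protected diketone 14 by loss of one ortho acetal on each aroyl ring. The phenols cannot be carried free through the organolithium steps, and the two ortho positions of each ring must be alike for an unambiguous metalation. The ketone differentiates them afterwards by chelation. The forward reaction has to stop at one acetal per ring and must not close a ring.

**14 ⇒ 12 + 13.** The aryl–acyl bond C4'–C4a' is cut, giving keto ester 12 and aryllithium 13, made by directed metalation of 9 (from 5-methoxyresorcinol 8). Electrophilic acylation of 8 would not reliably place the acyl group para to the methoxy group and needs Lewis acids that the diene does not tolerate. Metalation between the two acetal oxygens puts the carbonyl exactly where ring A' requires it. The forward reaction must attack the ester in the presence of a hindered ketone and two arylidene units.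

**12 ⇒ 11 ⇒ 5 + 10.** The bond C4–C4a is cut. Anhydride 5 is opened once by aryllithium 10 (from tris-acetal 7, from phloroglucinol 6). This one operation differentiates the two carboxyl carbons of a symmetrical four-carbon unit, which is what lets two different aroyl groups go onto one symmetrical diene. Acid 11 is converted into ester 12 by carboxylate alkylation, because an activated γ-keto acid would close to cyclic pseudo-acid derivatives.

**5 ⇒ 4 ⇒ 1 + 2.** Both arylidene double bonds are cut, leading to dimethyl succinate 1 and two molecules of 4-methoxybenzaldehyde 2. The C3–C3' bond of 17 is the C2–C3 bond of 1 and never has to be made. The double Stobbe condensation sets the E geometry at both double bonds, and diacid 4 is dehydrated to 5.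

## Roads not taken

**Alternative 1:** The cut is at the two C2–aryl bonds. A 3,3'-bichromone A1 would take up two 4-methoxyphenyl groups from the boronic acid under monovalent rhodium ([RhCl(C2H4)2]2 with a chiral diene), with protonation at C3 and C3', to give the tri-O-benzyl ether A2.
- Merits: the heterocycles arrive intact, chromones are robust, and rhodium–diene conjugate arylation of chromones is a well-developed enantioselective route to flavanones. In expected enantioselectivity per event this road has the better precedent than amine–thiourea closure of an enone that is not part of a 1,3-dicarbonyl system.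
- Weak points: the precedents concern chromones unsubstituted at C3. In A1 each acceptor is α-branched, is a vinylogous ester (far less electrophilic than a chalcone), and is flanked by a 5-alkoxy group. After the first addition the second acceptor carries a bulky flavanon-3-yl group. The electron-rich boronic acid protodeboronates during slow additions.
- Further cost: A1 is unsymmetrical, so it needs a cross-coupling of two separately made 3-functionalised chromones, and A2 must be debenzylated by hydrogenolysis beside two benzylic C2–O bonds.
- Comparison: the chosen plan sets against this a far more reactive acceptor, a precursor 15 reached from a double Stobbe condensation, metal-free stereocontrol and an acid deprotection.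

**Alternative 2:** The cut is at four C–C bonds around two molecules of CO. The iodoaryl alkynyl diether A3 would undergo oxidative addition to zerovalent palladium (from Pd(OAc)2 and PPh3), CO insertion, syn acylpalladation of the alkyne, a second CO insertion and acylation of the dimethoxyphenyl ring, giving the bichromanylidenedione A4.
- Merits: no other road forms as many bonds in one step. The C2 and C2' centres would come from asymmetric alkynylation of 4-methoxybenzaldehyde, which is dependable. In bond-forming power per step this road is superior to the chosen one.
- Weak points: the terminating step, acylation of an unfunctionalised arene C–H bond by an acylpalladium species, is the least precedented elementary step of all four plans. The propargylic aryl ethers of A3, doubly activated by the 4-methoxyphenyl groups, can ionise with zerovalent palladium to allenylpalladium species, which competes with oxidative addition at the iodide and would erase the stereocentres.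
- Further cost: A4 lacks the C3 and C3' centres and carries a 5'-methyl ether. A tetrasubstituted enedione must be reduced to the trans,trans product, the peri-methyl ether cleaved (reliable with BCl3) and the benzyl ethers removed, so at least three steps follow the key step.
- Comparison: the chosen plan sets against this a key step with much closer precedent, all four stereocentres from an achiral substrate, and one step afterwards.

**Alternative 3:** The cut is at C4–C4a and C4'–C4a'. The succinamide A5 would be activated at both dimethylamide groups with Tf2O and 2-fluoropyridine. Each 3,5-bis(benzyloxy)phenyl ether ring would attack its iminium carbon, and hydrolysis would give the tetra-O-benzyl ether A6.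
- Merits: the reaction class has the strongest precedent of the four key steps. The phloroglucinol ether rings are highly nucleophilic, their two ortho positions are equivalent, and the key step poses no question of asymmetric induction because all four stereocentres arrive with A5.
- Weak points: those stereocentres are exposed. Activation of an amide with an α-hydrogen leads to a keteniminium ion, which flattens C3 and C3', and the β-aryloxy groups can then be lost by elimination, which destroys C2 and C2'.
- Further cost: A5 needs four contiguous stereocentres on a β-aryloxy succinamide, so the stereochemical problem is moved and not solved. A6 has benzyl ethers at both C7 and C7', so the single 7'-methyl ether would require unselective monomethylation or an unsymmetrical A5.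
- Comparison: the chosen plan sets against the stronger precedent an achiral precursor 15, the 7/7' difference built in from the first aryl–acyl bond, and catalytic stereocontrol.

Key step: step 9

Assumption: of the two pseudoenantiomeric cinchona thioureas, one is taken to deliver the (2S,2'S) sense. It is not assigned in advance and would be identified by a trial on 15.

## Route

Step 1
Reactants: 1 dimethyl succinate; 2 4-methoxybenzaldehyde (2.2 equiv)
Product: 4 (2E,3E)-2,3-bis(4-methoxybenzylidene)succinic acid, via methyl hydrogen (2E,3E)-2,3-bis(4-methoxybenzylidene)succinate 3 (not isolated)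
Conditions: NaOMe (3 equiv), MeOH, reflux; then 2 M aq NaOH, reflux; then aq HCl, 0 °C
Reagents that add atoms: sodium hydroxide, [Na+].[OH-]
Why: Double Stobbe condensation (enolate addition, γ-lactone formation, E1cB ring opening) should install both anisylidene groups with the favoured E geometry, each aryl group trans to its own carboxyl; hydroxide then cleaves the surviving methyl ester and the diacid should crystallise on acidification.

Step 2
Reactants: 4 (2E,3E)-2,3-bis(4-methoxybenzylidene)succinic acid
Product: 5 (3E,4E)-3,4-bis(4-methoxybenzylidene)oxolane-2,5-dione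
Conditions: AcCl, CH2Cl2, reflux, dark
Reagents that add atoms: none
Why: Dehydrative cyclisation of a 1,4-diacid to the five-membered anhydride (a fulgide) with acetyl chloride is the standard preparation of such compounds and should keep the E,E geometry if light is excluded.

Step 3
Reactants: 6 phloroglucinol
Product: 7 1,3,5-tris(methoxymethoxy)benzene
Conditions: NaH (3.6 equiv), MOMCl (3.6 equiv), DMF, 0 °C to rt
Reagents that add atoms: chloromethyl methyl ether, COCCl
Why: Williamson-type O-alkylation of the phenoxide with a reactive α-chloro ether; the acetal is chosen because it directs ortho-lithiation, survives aryllithiums, and later leaves either by chelation (ortho to a ketone) or in acid.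

Step 4
Reactants: 8 5-methoxyresorcinol
Product: 9 1-methoxy-3,5-bis(methoxymethoxy)benzene
Conditions: NaH (2.4 equiv), MOMCl (2.4 equiv), DMF, 0 °C to rt
Reagents that add atoms: chloromethyl methyl ether, COCCl
Why: The same Williamson-type O-alkylation as in step 3; the methyl ether that will become the 7'-methoxy group is already in place.

Step 5
Reactants: 7 1,3,5-tris(methoxymethoxy)benzene (1.1 equiv); 5 (3E,4E)-3,4-bis(4-methoxybenzylidene)oxolane-2,5-dione
Product: 11 (2E,3E)-2,3-bis(4-methoxybenzylidene)-4-oxo-4-[2,4,6-tris(methoxymethoxy)phenyl]butanoic acid, via 2,4,6-tris(methoxymethoxy)phenyllithium 10 (not isolated)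
Conditions: n-BuLi (1.05 equiv), THF, 0 °C; then added to 5 in THF, −78 °C, dark; cold 0.5 M aq HCl to pH 3
Reagents that add atoms: none
Why: Directed ortho-metalation between two acetal oxygens (all three ring positions are equivalent) gives 10, which opens the anhydride by nucleophilic acyl substitution; the resulting 2,6-disubstituted aryl ketone is too hindered for a second addition and the lithium carboxylate is inert, so the two carbonyl carbons of 5 are differentiated in one operation.

Step 6
Reactants: 11 (2E,3E)-2,3-bis(4-methoxybenzylidene)-4-oxo-4-[2,4,6-tris(methoxymethoxy)phenyl]butanoic acid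
Product: 12 methyl (2E,3E)-2,3-bis(4-methoxybenzylidene)-4-oxo-4-[2,4,6-tris(methoxymethoxy)phenyl]butanoate
Conditions: MeI (1.5 equiv), K2CO3 (1.5 equiv), DMF, rt, dark
Reagents that add atoms: iodomethane, CI
Why: SN2 O-methylation of the potassium carboxylate should give the open-chain methyl ester; alkylating the carboxylate avoids the cyclic pseudo-acid derivatives that a γ-keto acid forms when its carboxyl group is made electrophilic.

Step 7
Reactants: 9 1-methoxy-3,5-bis(methoxymethoxy)benzene (1.4 equiv); 12 methyl (2E,3E)-2,3-bis(4-methoxybenzylidene)-4-oxo-4-[2,4,6-tris(methoxymethoxy)phenyl]butanoate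
Product: 14 (2E,3E)-2,3-bis(4-methoxybenzylidene)-1-[4-methoxy-2,6-bis(methoxymethoxy)phenyl]-4-[2,4,6-tris(methoxymethoxy)phenyl]butane-1,4-dione, via 4-methoxy-2,6-bis(methoxymethoxy)phenyllithium 13 (not isolated)
Conditions: n-BuLi (1.3 equiv), THF, 0 °C; then 12, THF, −78 to −20 °C, dark; AcOH, −78 °C
Reagents that add atoms: none
Why: Directed ortho-metalation of 9 should occur at the position flanked by the two acetal oxygens (cooperating, stronger directing groups than methoxy), and 13 then attacks the methyl ester by acyl substitution, the ketone of 12 being shielded by two ortho substituents and an α-branched alkenyl group; the new ketone is equally hindered, so the addition should stop there.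

Step 8
Reactants: 14 (2E,3E)-2,3-bis(4-methoxybenzylidene)-1-[4-methoxy-2,6-bis(methoxymethoxy)phenyl]-4-[2,4,6-tris(methoxymethoxy)phenyl]butane-1,4-dione
Product: 15 (2E,3E)-1-[2-hydroxy-4,6-bis(methoxymethoxy)phenyl]-4-[2-hydroxy-4-methoxy-6-(methoxymethoxy)phenyl]-2,3-bis(4-methoxybenzylidene)butane-1,4-dione
Conditions: MgBr2·OEt2 (3 equiv), Et2O–toluene, 0 °C to rt, dark; pH 7 phosphate buffer, 0 °C
Reagents that add atoms: none
Why: Chelation-controlled acetal cleavage: MgBr2 held between the ketone oxygen and one ortho acetal oxygen delivers bromide to the OCH2O carbon, and once one ortho oxygen per ring is a magnesium phenoxide chelated to the carbonyl, the remaining acetals have no free carbonyl to assist them; the same chelate holds the phenoxide oxygen away from the enone β-carbon until neutral work-up, in which the bromomethyl methyl ether released is hydrolysed.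

Step 9
Reactants: 15 (2E,3E)-1-[2-hydroxy-4,6-bis(methoxymethoxy)phenyl]-4-[2-hydroxy-4-methoxy-6-(methoxymethoxy)phenyl]-2,3-bis(4-methoxybenzylidene)butane-1,4-dione
Product: 16 (2S,3R)-5,7-bis(methoxymethoxy)-3-[(2S,3R)-7-methoxy-5-(methoxymethoxy)-2-(4-methoxyphenyl)-4-oxochroman-3-yl]-2-(4-methoxyphenyl)chroman-4-one
Conditions: quinidine- or quinine-derived 9-epi thiourea 1-[3,5-bis(trifluoromethyl)phenyl]-3-(6'-methoxycinchonan-9-yl)thiourea (20 mol%, pseudoenantiomer chosen for the 2S,2'S configuration), toluene, −20 °C, dark; filtration through silica
Reagents that add atoms: none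
Why: The quinuclidine nitrogen deprotonates the 2-hydroxyl of one aroyl ring while the thiourea hydrogen-bonds the ketone oxygen, the phenoxide adds to the anisylidene β-carbon of its own enone, the dienolate is protonated at C3 by the quinuclidinium ion, and the second aroyl unit repeats the sequence. The closest known reaction type is the cinchona-thiourea-catalysed asymmetric intramolecular oxa-Michael cyclisation of α-substituted 2'-hydroxychalcones to flavanones, here asked to run twice in one molecule. Ring C and ring C' each close 6-endo-trig, as in every chalcone–flavanone isomerisation. C2 and C2' are set by the catalyst, which selects the face of each β-carbon that the phenoxide attacks. C3 and C3' are set by protonation and, being α to the ketones, can equilibrate under the amine to the diequatorial 2,3-trans arrangement, so with (2S,2'S) fixed only the (3R,3'R) isomer remains. The step needs enantioselectivity in the first closure, catalyst rather than substrate control in the second, attack on the phenoxide's own enone rather than seven-membered attack on the other arylidene carbon, and α- rather than γ-protonation of the first dienolate. The substrate helps: it is achiral, each phenoxide reaches only its own β-carbon through a six-membered transition state, the dienolate character of the first intermediate accelerates the first closure, and the hydrogen bond from the 2-hydroxyl to the ketone keeps uncatalysed closure slow in toluene at low temperature. Because the same catalyst acts twice, a wrong-sense event leads to the unlike diastereomer, which chromatography removes, so 16 should be enriched in the desired enantiomer.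

Step 10
Reactants: 16 (2S,3R)-5,7-bis(methoxymethoxy)-3-[(2S,3R)-7-methoxy-5-(methoxymethoxy)-2-(4-methoxyphenyl)-4-oxochroman-3-yl]-2-(4-methoxyphenyl)chroman-4-one
Product: 17 ruixianglangdusu B, (2S,3R)-5,7-dihydroxy-3-[(2S,3R)-5-hydroxy-7-methoxy-2-(4-methoxyphenyl)-4-oxochroman-3-yl]-2-(4-methoxyphenyl)chroman-4-one
Conditions: 3 M HCl, MeOH–THF, 45 °C
Reagents that add atoms: none
Why: Acid-catalysed acetal exchange with methanol should remove the three methoxymethyl ethers as dimethoxymethane; flavanones need base to ring-open, and C3 and C3' already hold the thermodynamic trans arrangement, so no stereocentre is at risk.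

## Compound list

1 | dimethyl succinate | COC(=O)CCC(=O)OC | starting material
2 | 4-methoxybenzaldehyde | COc1ccc(C=O)cc1 | starting material
3 | methyl hydrogen (2E,3E)-2,3-bis(4-methoxybenzylidene)succinate | COC(=O)/C(=C/c1ccc(OC)cc1)C(=C/c1ccc(OC)cc1)\C(=O)O | intermediate (not isolated)
4 | (2E,3E)-2,3-bis(4-methoxybenzylidene)succinic acid | OC(=O)/C(=C/c1ccc(OC)cc1)C(=C/c1ccc(OC)cc1)\C(=O)O | intermediate
5 | (3E,4E)-3,4-bis(4-methoxybenzylidene)oxolane-2,5-dione | COc1ccc(/C=C2/C(=O)OC(=O)/C2=C/c2ccc(OC)cc2)cc1 | intermediate
6 | phloroglucinol | Oc1cc(O)cc(O)c1 | starting material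
7 | 1,3,5-tris(methoxymethoxy)benzene | COCOc1cc(OCOC)cc(OCOC)c1 | intermediate
8 | 5-methoxyresorcinol | COc1cc(O)cc(O)c1 | starting material
9 | 1-methoxy-3,5-bis(methoxymethoxy)benzene | COCOc1cc(OC)cc(OCOC)c1 | intermediate
10 | 2,4,6-tris(methoxymethoxy)phenyllithium | [Li]c1c(OCOC)cc(OCOC)cc1OCOC | intermediate (not isolated)
11 | (2E,3E)-2,3-bis(4-methoxybenzylidene)-4-oxo-4-[2,4,6-tris(methoxymethoxy)phenyl]butanoic acid | O=C(c1c(OCOC)cc(OCOC)cc1OCOC)/C(=C/c1ccc(OC)cc1)C(=C/c1ccc(OC)cc1)\C(=O)O | intermediate
12 | methyl (2E,3E)-2,3-bis(4-methoxybenzylidene)-4-oxo-4-[2,4,6-tris(methoxymethoxy)phenyl]butanoate | O=C(c1c(OCOC)cc(OCOC)cc1OCOC)/C(=C/c1ccc(OC)cc1)C(=C/c1ccc(OC)cc1)\C(=O)OC | intermediate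
13 | 4-methoxy-2,6-bis(methoxymethoxy)phenyllithium | [Li]c1c(OCOC)cc(OC)cc1OCOC | intermediate (not isolated)
14 | (2E,3E)-2,3-bis(4-methoxybenzylidene)-1-[4-methoxy-2,6-bis(methoxymethoxy)phenyl]-4-[2,4,6-tris(methoxymethoxy)phenyl]butane-1,4-dione | O=C(c1c(OCOC)cc(OCOC)cc1OCOC)/C(=C/c1ccc(OC)cc1)C(=C/c1ccc(OC)cc1)\C(=O)c1c(OCOC)cc(OC)cc1OCOC | intermediate
15 | (2E,3E)-1-[2-hydroxy-4,6-bis(methoxymethoxy)phenyl]-4-[2-hydroxy-4-methoxy-6-(methoxymethoxy)phenyl]-2,3-bis(4-methoxybenzylidene)butane-1,4-dione | O=C(c1c(O)cc(OCOC)cc1OCOC)/C(=C/c1ccc(OC)cc1)C(=C/c1ccc(OC)cc1)\C(=O)c1c(O)cc(OC)cc1OCOC | intermediate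
16 | (2S,3R)-5,7-bis(methoxymethoxy)-3-[(2S,3R)-7-methoxy-5-(methoxymethoxy)-2-(4-methoxyphenyl)-4-oxochroman-3-yl]-2-(4-methoxyphenyl)chroman-4-one | COc1ccc([C@H]2Oc3cc(OCOC)cc(OCOC)c3C(=O)[C@@H]2[C@H]2C(=O)c3c(OCOC)cc(OC)cc3O[C@@H]2c2ccc(OC)cc2)cc1 | intermediate
17 | ruixianglangdusu B, (2S,3R)-5,7-dihydroxy-3-[(2S,3R)-5-hydroxy-7-methoxy-2-(4-methoxyphenyl)-4-oxochroman-3-yl]-2-(4-methoxyphenyl)chroman-4-one | COc1ccc([C@H]2Oc3cc(O)cc(O)c3C(=O)[C@@H]2[C@H]2C(=O)c3c(O)cc(OC)cc3O[C@@H]2c2ccc(OC)cc2)cc1 | target

## Step count and least certain steps

Total: 10 steps. Longest linear sequence: 8 steps (steps 1, 2, 5, 6, 7, 8, 9 and 10, from dimethyl succinate 1); steps 3 and 4 are one-step side branches.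

**Step 9 (key step).** The most likely failures are:
- insufficient facial selectivity in the first closure, because the α-alkenyl enone lacks the second carbonyl on the α-carbon that gives the catalyst its firmest grip in the closest precedents;
- substrate rather than catalyst control in the second closure, because the new C2 and C3 centres sit directly beside the second enone;
- erosion by reversible ring opening if the product stays long with the amine.

Fallback: from 15, the classical thermodynamic closure with NaOAc in refluxing ethanol should form both rings without facial control and with trans C3 and C3'. It gives 16 together with its enantiomer ent-16 F1 and the racemic unlike diastereomer F2. F2 is removed on silica, and 16 is separated from F1 by preparative chromatography on a polysaccharide chiral stationary phase. The route is rejoined at 16, at the cost of more than half of the material.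

**Step 7.** Two processes threaten it: metalation of 9 partly at a position between the methoxy and an acetal group, which gives a regioisomeric aryllithium, and slow acyl substitution at the α-branched ester, which lets conjugate addition to an anisylidene unit compete.

Fallback: the lithiation mixture from 9 is quenched with iodine and the aryl iodide F3 is purified by crystallisation. Iodine–lithium exchange with n-BuLi at −78 °C then regenerates 13 as a single regioisomer. In parallel, 12 is converted with the chloromagnesium amide from N,O-dimethylhydroxylamine hydrochloride and i-PrMgCl into the Weinreb amide F4. Its chelated tetrahedral adduct tolerates an excess of 13 and warming. Acidic work-up returns to the route at 14.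

**Step 8.** Cleavage may run unevenly over the two rings, one losing a second acetal before the other has lost its first. The Lewis acid may also promote unselective ring closure of a freed phenol before the chiral catalyst is present.

Fallback: one ring at a time. From 12, MgBr2·OEt2 unveils the single ortho phenol of the phenol ester F5. Treatment with 2.3 equivalents of 13 forms the lithium phenoxide first (which also deactivates that ketone and its enone) and then acylates the ester to give the mono-phenol diketone F6. A second, separate MgBr2·OEt2 cleavage on the other ring returns to the route at 15.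

**Step 5.** Aryllithium 10 may add to an anisylidene β-carbon of the strongly electrophilic anhydride, or add twice through the ring-closed lactol.

Fallback: from 5, N,O-dimethylhydroxylamine (hydrochloride, pyridine) opens the anhydride to the Weinreb amide acid F7. With 2.2 equivalents of 10 the first equivalent forms the inert lithium carboxylate and the second adds to the amide to give a stable chelate. Acidic work-up returns to the route at 11.

**Step 1.** The second condensation has to enolise a position next to a carboxylate and may stall at the mono-anisylidene stage while the aldehyde is consumed by base.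

Fallback: stepwise condensation. From 1 and one equivalent of 2, a single Stobbe condensation gives the half-ester F8. Fischer esterification (MeOH, H2SO4) gives the diester F9. A second Stobbe condensation with 2 (KOt-Bu, t-BuOH) then leads to 3, which is saponified as before, and the route is rejoined at 4.

## Further compounds

F1 | step 9 | ent-16, (2R,3S)-5,7-bis(methoxymethoxy)-3-[(2R,3S)-7-methoxy-5-(methoxymethoxy)-2-(4-methoxyphenyl)-4-oxochroman-3-yl]-2-(4-methoxyphenyl)chroman-4-one | COc1ccc([C@@H]2Oc3cc(OCOC)cc(OCOC)c3C(=O)[C@H]2[C@@H]2C(=O)c3c(OCOC)cc(OC)cc3O[C@H]2c2ccc(OC)cc2)cc1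
F2 | step 9 | unlike diastereomer of 16 (formed as the racemate), (2S,3R)-5,7-bis(methoxymethoxy)-3-[(2R,3S)-7-methoxy-5-(methoxymethoxy)-2-(4-methoxyphenyl)-4-oxochroman-3-yl]-2-(4-methoxyphenyl)chroman-4-one | COc1ccc([C@H]2Oc3cc(OCOC)cc(OCOC)c3C(=O)[C@@H]2[C@@H]2C(=O)c3c(OCOC)cc(OC)cc3O[C@H]2c2ccc(OC)cc2)cc1
F3 | step 7 | 2-iodo-5-methoxy-1,3-bis(methoxymethoxy)benzene | COCOc1cc(OC)cc(OCOC)c1I
F4 | step 7 | (2E,3E)-N-methoxy-N-methyl-2,3-bis(4-methoxybenzylidene)-4-oxo-4-[2,4,6-tris(methoxymethoxy)phenyl]butanamide | O=C(c1c(OCOC)cc(OCOC)cc1OCOC)/C(=C/c1ccc(OC)cc1)C(=C/c1ccc(OC)cc1)\C(=O)N(C)OC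
F5 | step 8 | methyl (2E,3E)-4-[2-hydroxy-4,6-bis(methoxymethoxy)phenyl]-2,3-bis(4-methoxybenzylidene)-4-oxobutanoate | O=C(c1c(O)cc(OCOC)cc1OCOC)/C(=C/c1ccc(OC)cc1)C(=C/c1ccc(OC)cc1)\C(=O)OC
F6 | step 8 | (2E,3E)-1-[2-hydroxy-4,6-bis(methoxymethoxy)phenyl]-4-[4-methoxy-2,6-bis(methoxymethoxy)phenyl]-2,3-bis(4-methoxybenzylidene)butane-1,4-dione | O=C(c1c(O)cc(OCOC)cc1OCOC)/C(=C/c1ccc(OC)cc1)C(=C/c1ccc(OC)cc1)\C(=O)c1c(OCOC)cc(OC)cc1OCOC
F7 | step 5 | (2E,3E)-4-[methoxy(methyl)amino]-2,3-bis(4-methoxybenzylidene)-4-oxobutanoic acid | CON(C)C(=O)/C(=C/c1ccc(OC)cc1)C(=C/c1ccc(OC)cc1)\C(=O)O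
F8 | step 1 | (E)-3-(methoxycarbonyl)-4-(4-methoxyphenyl)but-3-enoic acid | COC(=O)/C(=C/c1ccc(OC)cc1)CC(=O)O
F9 | step 1 | dimethyl (E)-2-(4-methoxybenzylidene)succinate | COC(=O)/C(=C/c1ccc(OC)cc1)CC(=O)OC
A1 | alternative 1 | 5,7-bis(benzyloxy)-3-[5-(benzyloxy)-7-methoxy-4-oxo-4H-chromen-3-yl]-4H-chromen-4-one | O=c1c(-c2coc3cc(OC)cc(OCc4ccccc4)c3c2=O)coc2cc(OCc3ccccc3)cc(OCc3ccccc3)c12
A2 | alternative 1 | (2S,3R)-5,7-bis(benzyloxy)-3-[(2S,3R)-5-(benzyloxy)-7-methoxy-2-(4-methoxyphenyl)-4-oxochroman-3-yl]-2-(4-methoxyphenyl)chroman-4-one | COc1ccc([C@H]2Oc3cc(OCc4ccccc4)cc(OCc4ccccc4)c3C(=O)[C@@H]2[C@H]2C(=O)c3c(OCc4ccccc4)cc(OC)cc3O[C@@H]2c2ccc(OC)cc2)cc1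
A3 | alternative 2 | 1,5-bis(benzyloxy)-3-{[(1R,4R)-4-(3,5-dimethoxyphenoxy)-1,4-bis(4-methoxyphenyl)but-2-yn-1-yl]oxy}-2-iodobenzene | COc1ccc([C@@H](Oc2cc(OCc3ccccc3)cc(OCc3ccccc3)c2I)C#C[C@H](Oc2cc(OC)cc(OC)c2)c2ccc(OC)cc2)cc1
A4 | alternative 2 | (Z)-(2R,2'R)-5,7-bis(benzyloxy)-5',7'-dimethoxy-2,2'-bis(4-methoxyphenyl)-[3,3'-bichromanylidene]-4,4'-dione | COc1ccc([C@H]2Oc3cc(OCc4ccccc4)cc(OCc4ccccc4)c3C(=O)/C2=C2\C(=O)c3c(OC)cc(OC)cc3O[C@@H]2c2ccc(OC)cc2)cc1
A5 | alternative 3 | (2R,3R)-2,3-bis{(S)-[3,5-bis(benzyloxy)phenoxy](4-methoxyphenyl)methyl}-N,N,N',N'-tetramethylsuccinamide | COc1ccc([C@@H](Oc2cc(OCc3ccccc3)cc(OCc3ccccc3)c2)[C@H](C(=O)N(C)C)[C@@H](C(=O)N(C)C)[C@H](Oc2cc(OCc3ccccc3)cc(OCc3ccccc3)c2)c2ccc(OC)cc2)cc1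
A6 | alternative 3 | (2S,3R)-5,7-bis(benzyloxy)-3-[(2S,3R)-5,7-bis(benzyloxy)-2-(4-methoxyphenyl)-4-oxochroman-3-yl]-2-(4-methoxyphenyl)chroman-4-one | COc1ccc([C@H]2Oc3cc(OCc4ccccc4)cc(OCc4ccccc4)c3C(=O)[C@@H]2[C@H]2C(=O)c3c(OCc4ccccc4)cc(OCc4ccccc4)cc3O[C@@H]2c2ccc(OC)cc2)cc1
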